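**Plan**
1. Retrosynthetic cuts: the chain ketone goes back to a secondary allylic alcohol; then the C(sp3)–C(sp2) bond between the (CH2)3 tether and the enone β-carbon; then the tether–C2 bond of the pyranone (as an allyl group); then both ring bonds C3–C4 and O1–C2 of the pyranone at once; in the left half ArCH2–CH= and CH(O)–CH2.
2. Forward: the 2H-pyran-3(6H)-one, the only ring to be made, arises first by Pd-catalysed [4+2] heteroannulation of a (Z)-γ-hydroxy vinyl iodide with buta-1,2-diene; its carbonyl is carried as C=CH2 and then cleaved. C2 is allylated, the allyl group is hydroborated and coupled to the aryl dienyl iodide, and MnO2 makes the chain ketone last.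
3. Enabling feature: the ring unit O1–C6(Me)2–C5=C4 holds the ring oxygen and the enone α-carbon C4 cis on one double bond, and C3–C2 (an sp2 carbon next to an O-bearing sp3 carbon) maps onto the central and the substituted carbon of an allene.
4. Stereochemistry: the one stereocentre (C2 of the pyranone, S) is set by the PHOX–palladium catalyst in the decarboxylative allylation (step 5); both E trisubstituted alkenes come from syn carbo- or hydrometalation followed by couplings with retention.

Key step: step 2

Remark: the carbinol centre made in step 9 is carried as a racemate (epimer mixtures later) because step 15 turns it into the ketone; but-2-ynal is taken as a purchasable aldehyde.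

**Step 1**
Reactants: 1 ethyl (Z)-3-iodoprop-2-enoate
Product: 3 (Z)-4-iodo-2-methylbut-3-en-2-ol, via methyl ketone 2 (not isolated)
Conditions: MeMgBr (2.5 equiv), THF, −78 → 0 °C; aq NH4Cl
Reagents that add atoms: methylmagnesium bromide C[Mg]Br
Why: Double 1,2-addition of the Grignard reagent to the ester (through ketone 2) should give the tertiary alcohol, the vinylic C–I bond and its Z geometry being untouched at low temperature.

**Step 2**
Reactants: 3 (Z)-4-iodo-2-methylbut-3-en-2-ol; 4 buta-1,2-diene
Product: 5 rac-2,6,6-trimethyl-3-methylidene-3,6-dihydro-2H-pyran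
Conditions: Pd(OAc)2 (5 mol %), PPh3 (10 mol %), K2CO3 (2 equiv), n-Bu4NCl (1 equiv), 4 (3 equiv), DMF, 70 °C, sealed tube
Reagents that add atoms: none
Why: Zerovalent palladium (formed in situ from Pd(OAc)2 and PPh3) inserts into the vinylic C–I bond of 3 with retention of the Z geometry, the vinylpalladium iodide adds across the unsubstituted C=C of allene 4 so that the vinyl carbon is joined to the central allene carbon, and the resulting η3-allylpalladium species is captured at its methyl-bearing terminus by the tertiary hydroxyl (deprotonated by carbonate), which releases zerovalent palladium again. The closest known reaction type is the Larock heteroannulation of 1,2-dienes with aryl and vinylic iodides that carry an OH or NH nucleophile. The one ring that closes is the six-membered dihydropyran, by C–O bond formation in a 6-exo attack of oxygen on the allyl terminus; the CH2 terminus is left as the exocyclic methylidene that masks the C3 carbonyl. The new stereocentre at C2 is formed without control (racemic), which does not matter because it is flattened in step 4 and set in step 5. Regioselectivity is needed twice: the vinyl group must go to the central allene carbon, which is the normal course of carbopalladation of allenes because it leads to the allyl complex, and oxygen must attack the substituted terminus and not CH2 (either attack gives a six-membered ring), which is the usual preference of heteroatom nucleophiles in these annulations. The cis placement of C–Pd and the CMe2–OH arm on the Z double bond is what lets the alkoxide reach the allyl unit.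

**Step 3**
Reactants: 5 rac-2,6,6-trimethyl-3-methylidene-3,6-dihydro-2H-pyran
Product: 7 rac-2,6,6-trimethyl-2H-pyran-3(6H)-one, via diol 6 (not isolated)
Conditions: OsO4 (2 mol %), NaIO4 (4 equiv), 2,6-lutidine (2 equiv), dioxane/H2O 3:1, 0 °C → rt
Reagents that add atoms: osmium tetroxide O=[Os](=O)(=O)=O; sodium periodate [Na+].[O-]I(=O)(=O)=O
Why: Lemieux–Johnson oxidative cleavage: osmylation should choose the accessible exocyclic 1,1-disubstituted methylidene over the ring cis-alkene shielded by the CMe2 group, periodate cleaves diol 6, and the ring alkene then belongs to an enone and resists further osmylation.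

**Step 4**
Reactants: 7 rac-2,6,6-trimethyl-2H-pyran-3(6H)-one
Product: 9 prop-2-en-1-yl 2,6,6-trimethyl-6H-pyran-3-yl carbonate, via lithium dienolate 8 (not isolated)
Conditions: LiN(SiMe3)2 (1.1 equiv), TMEDA, THF, −78 °C; allyl chloroformate, −78 °C
Reagents that add atoms: allyl chloroformate C=CCOC(=O)Cl
Why: Deprotonation at C2, the only enolisable position, and O-acylation of the lithium dienolate by the chloroformate should give the allyl enol carbonate; the oxygen substituent at C3 and the gem-dimethyl group at C6 bias this 2H-pyran towards the closed valence isomer.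

**Step 5**
Reactants: 9 prop-2-en-1-yl 2,6,6-trimethyl-6H-pyran-3-yl carbonate
Product: 10 (2S)-2,6,6-trimethyl-2-(prop-2-en-1-yl)-2H-pyran-3(6H)-one
Conditions: Pd2(dba)3 (2.5 mol %), (S)-t-BuPHOX (6.25 mol %), THF, 25 °C
Reagents that add atoms: none
Why: Decarboxylative asymmetric allylic alkylation (Tsuji–Trost type): zerovalent palladium ionises the allyl carbonate, CO2 is lost, and C–C bond formation within the chiral allylpalladium enolate sets the quaternary C2, expected to be S with the (S)-ligand by analogy with 2-methylcycloalkanone enolates (sense to be confirmed, antipodal ligand otherwise) and with high enantiomeric excess.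

**Step 6**
Reactants: 11 4-methoxy-3-methylphenol
Product: 12 (4-methoxy-3-methylphenoxy)tri(propan-2-yl)silane
Conditions: TIPSCl, imidazole, DMF, rt
Reagents that add atoms: triisopropylsilyl chloride CC(C)[Si](Cl)(C(C)C)C(C)C
Why: Standard silylation of the phenol; the bulky TIPS ether protects the oxygen and blocks its own ortho positions for step 7.

**Step 7**
Reactants: 12 (4-methoxy-3-methylphenoxy)tri(propan-2-yl)silane
Product: 14 [2-methoxy-3-methyl-5-(triisopropylsilyloxy)phenyl]methanol, via aryllithium 13 (not isolated)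
Conditions: n-BuLi, TMEDA, Et2O, 0 °C → rt; (CH2O)n, −78 °C → rt
Reagents that add atoms: paraformaldehyde (as formaldehyde) C=O
Why: Directed ortho-metalation: the methoxy group directs lithiation to its only free ortho position (the OTIPS group is a poor and hindered director), and the aryllithium is hydroxymethylated by formaldehyde.

**Step 8**
Reactants: 14 [2-methoxy-3-methyl-5-(triisopropylsilyloxy)phenyl]methanol
Product: 16 [3-(chloromethyl)-4-methoxy-5-methylphenoxy]tri(propan-2-yl)silane, via benzylic mesylate 15 (not isolated)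
Conditions: MsCl, Et3N, CH2Cl2, 0 °C; LiCl, DMF, rt
Reagents that add atoms: methanesulfonyl chloride CS(=O)(=O)Cl; lithium chloride [Li+].[Cl-]
Why: Mesylation followed by SN2 displacement with chloride is a routine conversion of an electron-rich benzylic alcohol into the chloride and leaves the aryl silyl ether intact.

**Step 9**
Reactants: 17 but-2-ynal; 18 3-bromoprop-1-yne
Product: 19 rac-hepta-1,5-diyn-4-ol
Conditions: Zn dust, THF, 0 °C → rt; aq NH4Cl
Reagents that add atoms: none
Why: Barbier propargylation: the allenylzinc bromide formed in the flask adds to the aldehyde through its γ-carbon to give the homopropargylic alcohol; the new carbinol centre is racemic on purpose.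

**Step 10**
Reactants: 19 rac-hepta-1,5-diyn-4-ol
Product: 20 rac-tert-butyl(hepta-1,5-diyn-4-yloxy)dimethylsilane
Conditions: TBSCl, imidazole, DMF, rt
Reagents that add atoms: tert-butyldimethylsilyl chloride CC(C)(C)[Si](C)(C)Cl
Why: Standard silylation of the secondary alcohol, needed for the organoaluminium and zirconium hydride steps.

**Step 11**
Reactants: 20 rac-tert-butyl(hepta-1,5-diyn-4-yloxy)dimethylsilane; 16 [3-(chloromethyl)-4-methoxy-5-methylphenoxy]tri(propan-2-yl)silane
Product: 22 (E)-1-[2-methoxy-3-methyl-5-(triisopropylsilyloxy)phenyl]-3-methyl-5-(tert-butyldimethylsilyloxy)oct-2-en-6-yne, via vinylalane 21 (not isolated)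
Conditions: Me3Al (2.2 equiv), Cp2ZrCl2 (0.2 equiv), CH2Cl2, 0 °C → rt, excess Me3Al removed in vacuo; 16, Pd(PPh3)4 (5 mol %), THF, rt
Reagents that add atoms: trimethylaluminium C[Al](C)C
Why: Zirconium-catalysed syn-carboalumination (Negishi) of the terminal alkyne places methyl on the internal carbon and leaves the internal alkyne, and palladium-catalysed coupling of the alkenylalane with the benzylic chloride proceeds with retention to give the E trisubstituted alkene.

**Step 12**
Reactants: 22 (E)-1-[2-methoxy-3-methyl-5-(triisopropylsilyloxy)phenyl]-3-methyl-5-(tert-butyldimethylsilyloxy)oct-2-en-6-yne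
Product: 24 (2E,6E)-7-iodo-1-[2-methoxy-3-methyl-5-(triisopropylsilyloxy)phenyl]-3-methyl-5-(tert-butyldimethylsilyloxy)octa-2,6-diene, via vinylzirconocene 23 (not isolated)
Conditions: Cp2Zr(H)Cl (2.2 equiv), THF, rt → 40 °C; I2, 0 °C
Reagents that add atoms: iodine II
Why: Hydrozirconation: syn addition of Zr–H with zirconium on the less hindered, methyl-bearing alkyne carbon (equilibrated by excess hydride), then iodinolysis with retention should give the (E)-vinyl iodide; the trisubstituted alkene does not react.

**Step 13**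
Reactants: 10 (2S)-2,6,6-trimethyl-2-(prop-2-en-1-yl)-2H-pyran-3(6H)-one; 25 9-borabicyclo[3.3.1]nonane (9-BBN); 24 (2E,6E)-7-iodo-1-[2-methoxy-3-methyl-5-(triisopropylsilyloxy)phenyl]-3-methyl-5-(tert-butyldimethylsilyloxy)octa-2,6-diene
Product: 27 (2S)-2-[(4E,8E)-6-(tert-butyldimethylsilyloxy)-10-[2-methoxy-3-methyl-5-(triisopropylsilyloxy)phenyl]-4,8-dimethyldeca-4,8-dien-1-yl]-2,6,6-trimethyl-2H-pyran-3(6H)-one (both carbinol epimers), via alkylborane 26 (not isolated)
Conditions: 25 (1.1 equiv), THF, 0 °C → rt; 24, PdCl2(dppf) (5 mol %), AsPh3 (10 mol %), K3PO4 (3 M aq), DMF, rt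
Reagents that add atoms: none
Why: Anti-Markovnikov hydroboration of the monosubstituted alkene by 9-BBN (expected to be faster than reduction of the hindered, conjugated ring ketone) and B-alkyl Suzuki–Miyaura coupling with retention of the iodide geometry; the ring ketone is not enolisable and C2 is untouched.

**Step 14**
Reactants: 27 (bis-silyl ether from step 13)
Product: 28 (2S)-2-[(4E,8E)-6-hydroxy-10-(5-hydroxy-2-methoxy-3-methylphenyl)-4,8-dimethyldeca-4,8-dien-1-yl]-2,6,6-trimethyl-2H-pyran-3(6H)-one (both carbinol epimers)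
Conditions: n-Bu4NF (3 equiv), THF, 0 °C → rt
Reagents that add atoms: none
Why: Fluoride cleaves the aryl and the alkyl Si–O bond in one operation; no base-sensitive skipped enone is present yet.

**Step 15**
Reactants: 28 (diol from step 14)
Product: 29 (2S)-2-[(4E,8E)-10-(5-hydroxy-2-methoxy-3-methylphenyl)-4,8-dimethyl-6-oxodeca-4,8-dien-1-yl]-2,6,6-trimethyl-2H-pyran-3(6H)-one (target)
Conditions: activated MnO2 (excess), CH2Cl2, rt
Reagents that add atoms: none
Why: MnO2 oxidises the allylic alcohol selectively under neutral conditions, so the β,γ-double bond should not move into conjugation and the phenol is left alone; both carbinol epimers converge on the one ketone.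

**Compound list**
1 | ethyl (Z)-3-iodoprop-2-enoate | CCOC(=O)/C=C\I | starting material
2 | (Z)-4-iodobut-3-en-2-one | CC(=O)/C=C\I | intermediate (not isolated)
3 | (Z)-4-iodo-2-methylbut-3-en-2-ol | CC(C)(O)/C=C\I | intermediate
4 | buta-1,2-diene | C=C=CC | starting material
5 | rac-2,6,6-trimethyl-3-methylidene-3,6-dihydro-2H-pyran | CC1OC(C)(C)C=CC1=C | intermediate
6 | rac-3-(hydroxymethyl)-2,6,6-trimethyl-3,6-dihydro-2H-pyran-3-ol (diastereomer mixture) | CC1OC(C)(C)C=CC1(O)CO | intermediate (not isolated)
7 | rac-2,6,6-trimethyl-2H-pyran-3(6H)-one | CC1OC(C)(C)C=CC1=O | intermediate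
8 | lithium 2,6,6-trimethyl-6H-pyran-3-olate | [Li]OC1=C(C)OC(C)(C)C=C1 | intermediate (not isolated)
9 | prop-2-en-1-yl 2,6,6-trimethyl-6H-pyran-3-yl carbonate | C=CCOC(=O)OC1=C(C)OC(C)(C)C=C1 | intermediate
10 | (2S)-2,6,6-trimethyl-2-(prop-2-en-1-yl)-2H-pyran-3(6H)-one | C=CC[C@]1(C)OC(C)(C)C=CC1=O | intermediate
11 | 4-methoxy-3-methylphenol | COc1ccc(O)cc1C | starting material
12 | (4-methoxy-3-methylphenoxy)tri(propan-2-yl)silane | COc1ccc(O[Si](C(C)C)(C(C)C)C(C)C)cc1C | intermediate
13 | [2-methoxy-3-methyl-5-(triisopropylsilyloxy)phenyl]lithium | COc1c([Li])cc(O[Si](C(C)C)(C(C)C)C(C)C)cc1C | intermediate (not isolated)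
14 | [2-methoxy-3-methyl-5-(triisopropylsilyloxy)phenyl]methanol | COc1c(CO)cc(O[Si](C(C)C)(C(C)C)C(C)C)cc1C | intermediate
15 | [2-methoxy-3-methyl-5-(triisopropylsilyloxy)phenyl]methyl methanesulfonate | COc1c(COS(C)(=O)=O)cc(O[Si](C(C)C)(C(C)C)C(C)C)cc1C | intermediate (not isolated)
16 | [3-(chloromethyl)-4-methoxy-5-methylphenoxy]tri(propan-2-yl)silane | COc1c(CCl)cc(O[Si](C(C)C)(C(C)C)C(C)C)cc1C | intermediate
17 | but-2-ynal | CC#CC=O | starting material
18 | 3-bromoprop-1-yne (propargyl bromide) | C#CCBr | starting material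
19 | rac-hepta-1,5-diyn-4-ol | CC#CC(O)CC#C | intermediate
20 | rac-tert-butyl(hepta-1,5-diyn-4-yloxy)dimethylsilane | CC#CC(O[Si](C)(C)C(C)(C)C)CC#C | intermediate
21 | dimethyl[(1E)-2-methyl-4-(tert-butyldimethylsilyloxy)hept-1-en-5-yn-1-yl]alumane | CC#CC(O[Si](C)(C)C(C)(C)C)C/C(C)=C/[Al](C)C | intermediate (not isolated)
22 | (E)-1-[2-methoxy-3-methyl-5-(triisopropylsilyloxy)phenyl]-3-methyl-5-(tert-butyldimethylsilyloxy)oct-2-en-6-yne (racemic) | COc1c(C)cc(O[Si](C(C)C)(C(C)C)C(C)C)cc1C/C=C(\C)CC(O[Si](C)(C)C(C)(C)C)C#CC | intermediate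
23 | (E)-alkenylzirconocene chloride, Cp2Zr(Cl) on C7 of the octa-2,6-diene numbered as in 24 | COc1c(C)cc(O[Si](C(C)C)(C(C)C)C(C)C)cc1C/C=C(\C)CC(O[Si](C)(C)C(C)(C)C)/C=C(\C)[Zr](Cl)(C1C=CC=C1)C1C=CC=C1 | intermediate (not isolated)
24 | (2E,6E)-7-iodo-1-[2-methoxy-3-methyl-5-(triisopropylsilyloxy)phenyl]-3-methyl-5-(tert-butyldimethylsilyloxy)octa-2,6-diene (racemic) | COc1c(C)cc(O[Si](C(C)C)(C(C)C)C(C)C)cc1C/C=C(\C)CC(O[Si](C)(C)C(C)(C)C)/C=C(\C)I | intermediate
25 | 9-borabicyclo[3.3.1]nonane (9-BBN) | B1C2CCCC1CCC2 | starting material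
26 | (2S)-2-[3-(9-borabicyclo[3.3.1]nonan-9-yl)propyl]-2,6,6-trimethyl-2H-pyran-3(6H)-one | B1(C2CCCC1CCC2)CCC[C@]1(C)OC(C)(C)C=CC1=O | intermediate (not isolated)
27 | (2S)-2-[(4E,8E)-6-(tert-butyldimethylsilyloxy)-10-[2-methoxy-3-methyl-5-(triisopropylsilyloxy)phenyl]-4,8-dimethyldeca-4,8-dien-1-yl]-2,6,6-trimethyl-2H-pyran-3(6H)-one (carbinol epimers) | COc1c(C)cc(O[Si](C(C)C)(C(C)C)C(C)C)cc1C/C=C(\C)CC(O[Si](C)(C)C(C)(C)C)/C=C(\C)CCC[C@]1(C)OC(C)(C)C=CC1=O | intermediate
28 | (2S)-2-[(4E,8E)-6-hydroxy-10-(5-hydroxy-2-methoxy-3-methylphenyl)-4,8-dimethyldeca-4,8-dien-1-yl]-2,6,6-trimethyl-2H-pyran-3(6H)-one (carbinol epimers) | COc1c(C)cc(O)cc1C/C=C(\C)CC(O)/C=C(\C)CCC[C@]1(C)OC(C)(C)C=CC1=O | intermediate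
29 | (2S)-2-[(4E,8E)-10-(5-hydroxy-2-methoxy-3-methylphenyl)-4,8-dimethyl-6-oxodeca-4,8-dien-1-yl]-2,6,6-trimethyl-2H-pyran-3(6H)-one | COc1c(C)cc(O)cc1C/C=C(\C)CC(=O)/C=C(\C)CCC[C@]1(C)OC(C)(C)C=CC1=O | target

**Step count:** 15 steps in total. Longest linear sequence: 8 steps (1, 2, 3, 4, 5, 13, 14, 15, or equally 6, 7, 8, 11, 12, 13, 14, 15).

**Steps most likely to fail**

Step 2. The allylpalladium intermediate may be captured at the wrong terminus (oxygen attack at CH2, giving the ethylidene isomer), may lose a β-hydride to give open-chain trienes, or the exocyclic double bond of the product may migrate into the ring; the volatility of the product adds handling loss. The fallback makes the same two ring bonds by known anionic chemistry in two operations, sets out from 3 and comes back at 7, so that steps 2 and 3 are not needed. 3 is deprotonated with n-BuLi and subjected to iodine–lithium exchange with t-BuLi (2 equiv, Et2O, −78 °C) to give lithium (Z)-4-lithio-2-methylbut-3-en-2-olate F2. This is acylated at carbon by 2-chloro-N-methoxy-N-methylpropanamide F1 (made beforehand from 2-chloropropanoyl chloride, N,O-dimethylhydroxylamine hydrochloride and Et3N), which after mild acidic work-up should give (Z)-2-chloro-6-hydroxy-6-methylhept-4-en-3-one F3. K2CO3 in MeCN then closes the ring by intramolecular O-alkylation (6-exo-tet displacement of the secondary α-keto chloride by the tertiary alkoxide) to give 7.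

Step 5. The chiral palladium complex may discriminate the two faces of the cyclic dienolate insufficiently, so that enantiomeric purity is lost at the only stereocentre; material may also be lost if the dienolate, a 2H-pyran, opens electrocyclically. The fallback takes the stereochemistry from a reagent-controlled reduction and a separation instead, sets out from 9 and comes back at 10. 9 is allylated without a chiral ligand (Pd(PPh3)4, THF) to racemic 2,6,6-trimethyl-2-(prop-2-en-1-yl)-2H-pyran-3(6H)-one F4. Reduction with BH3·SMe2 under one enantiomer of the 2-methyl-CBS-oxazaborolidine (Corey–Bakshi–Shibata reduction) turns the two enantiomers into diastereomeric allylic alcohols, drawn here for the catalyst that gives the 3R carbinol: (2S,3R)-2,6,6-trimethyl-2-(prop-2-en-1-yl)-3,6-dihydro-2H-pyran-3-ol F5 and its (2R,3R) diastereomer F6. These are separated by chromatography, and MnO2 oxidation of F5 returns 10.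

Step 13. 9-BBN may reduce the ring enone in a 1,2-sense in competition with hydroboration of the allyl group. The fallback masks the ketone at the alcohol level, sets out from 10 and comes back at 29. Luche reduction (NaBH4, CeCl3·7H2O, MeOH) of 10 gives (2S)-2,6,6-trimethyl-2-(prop-2-en-1-yl)-3,6-dihydro-2H-pyran-3-ol F7 as a mixture of C3 epimers, which is silylated (TBSCl, imidazole) to the tert-butyldimethylsilyl ether F8. Hydroboration with 9-BBN gives the alkylborane F9, which is coupled with 24 under the conditions of step 13 to the tris-silyl ether F10. n-Bu4NF removes all three silyl groups to give the triol F11, and excess MnO2 oxidises both allylic alcohols (ring and chain) to give 29.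

**Further compounds**
F1 | step 2 | 2-chloro-N-methoxy-N-methylpropanamide | CC(Cl)C(=O)N(C)OC
F2 | step 2 | lithium (Z)-4-lithio-2-methylbut-3-en-2-olate | [Li]/C=C\C(C)(C)O[Li]
F3 | step 2 | (Z)-2-chloro-6-hydroxy-6-methylhept-4-en-3-one | CC(Cl)C(=O)/C=C\C(C)(C)O
F4 | step 5 | rac-2,6,6-trimethyl-2-(prop-2-en-1-yl)-2H-pyran-3(6H)-one | C=CCC1(C)OC(C)(C)C=CC1=O
F5 | step 5 | (2S,3R)-2,6,6-trimethyl-2-(prop-2-en-1-yl)-3,6-dihydro-2H-pyran-3-ol | C=CC[C@]1(C)OC(C)(C)C=C[C@H]1O
F6 | step 5 | (2R,3R)-2,6,6-trimethyl-2-(prop-2-en-1-yl)-3,6-dihydro-2H-pyran-3-ol | C=CC[C@@]1(C)OC(C)(C)C=C[C@H]1O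
F7 | step 13 | (2S)-2,6,6-trimethyl-2-(prop-2-en-1-yl)-3,6-dihydro-2H-pyran-3-ol (both C3 epimers) | C=CC[C@]1(C)OC(C)(C)C=CC1O
F8 | step 13 | tert-butyldimethyl{[(2S)-2,6,6-trimethyl-2-(prop-2-en-1-yl)-3,6-dihydro-2H-pyran-3-yl]oxy}silane | C=CC[C@]1(C)OC(C)(C)C=CC1O[Si](C)(C)C(C)(C)C
F9 | step 13 | 9-{3-[(2S)-3-(tert-butyldimethylsilyloxy)-2,6,6-trimethyl-3,6-dihydro-2H-pyran-2-yl]propyl}-9-borabicyclo[3.3.1]nonane | B1(C2CCCC1CCC2)CCC[C@]1(C)OC(C)(C)C=CC1O[Si](C)(C)C(C)(C)C
F10 | step 13 | tris-silyl ether: analogue of 27 with the ring C3 carbonyl replaced by CH–OSi(t-Bu)Me2 | COc1c(C)cc(O[Si](C(C)C)(C(C)C)C(C)C)cc1C/C=C(\C)CC(O[Si](C)(C)C(C)(C)C)/C=C(\C)CCC[C@]1(C)OC(C)(C)C=CC1O[Si](C)(C)C(C)(C)C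
F11 | step 13 | triol: analogue of 28 with the ring C3 carbonyl replaced by CH–OH | COc1c(C)cc(O)cc1C/C=C(\C)CC(O)/C=C(\C)CCC[C@]1(C)OC(C)(C)C=CC1O
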